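(The earlier runs and the new flask were generated by integration from invented constants, and the scatter is random.)

One exchange per complex per hour is the unit of this reckoning: each exchange uses one incoming ligand, and a complex needs two of them to become complex with two exchanged.

| flask | starting complex | incoming ligand | remark | time |
|---|---|---|---|---|
| larch | 0.20 M | 0.27 M | run made earlier |  |
| oak | 0.20 M | 0.49 M | run made earlier |  |
| south-west | 0.20 M | 0.100 M |  | 30 h |
| west | 0.20 M | 0.400 M |  | 30 h |
| south-east | 0.20 M | 0.600 M |  | 30 h |

| run | time / h | complex with two exchanged / % | starting complex / % |
|---|---|---|---|
| larch | 1.50 | 39.4 | 19.5 |
| larch | 3.00 | 43.9 | 17.3 |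
| larch | 6.00 | 44.9 | 16.2 |
| larch | 12.0 | 43.9 | 16.4 |
| larch | 20.0 | 44.5 | 16.1 |
| oak | 4.00 | 92.7 | 0.3 |
| oak | 8.00 | 92.4 | 0.5 |
| oak | 12.0 | 92.3 | 0 |
| oak | 15.0 | 93.2 | 0.3 |
| oak | 20.0 | 92.7 | 0.5 |

(scatter of a reading: 0.5 percentage points)

* which of these holds the largest part of the starting complex at the end of south-west (starting complex / complex with one exchanged / complex with two exchanged)
* which of these holds the largest part of the starting complex at the end of west (starting complex / complex with one exchanged / complex with two exchanged)
* which of these holds the largest part of the starting complex at the end of south-east (starting complex / complex with one exchanged / complex with two exchanged)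
* final complex with two exchanged in west, as a percentage of the starting complex charged

- a reading or a percentage of complex with two exchanged counts all its forms, free or not

By a reckoning separate from the forecast, the larch readings show the starting complex falling by 1.63 e-foldings in the first 1.50 h. Counting the unread rest as complex with one exchanged, larch then held 0.0302 M of incoming ligand, a logarithmic mean of 0.109 M over that stretch. Scaled to the charge of west, and assuming the second exchange about as fast as the first, this gives an estimated starting rate of 3.98 h⁻¹ in west. Over 30 h that makes 119, the turnover count: the exchanges per complex that the starting rate would pay for if it never slowed.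

West is charged 2.00 ligands per complex, just the exchanges needed, so c(incoming ligand) and the unexchanged sites fall together. The rate therefore falls by the square of their common factor, and about one part in the count remains: 0.837% of the ligand, with the rate down 14300-fold and 1.67% of the complex one exchange short. The oak readings, at 2.45 ligands per complex, average 92.7%; taking that reading as what west tends to, less the share one exchange short, this reckoning puts west near 91.0%.

The forecast, taking “both earlier runs at equilibrium”, chooses starting complex for south-west, complex with two exchanged for west and complex with two exchanged for south-east, and gives 80% for west, within 74% to 84%, which differs from the 91.0% of the reckoning above.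

The flasks hold most as starting complex in south-west, complex with two exchanged in west and complex with two exchanged in south-east.

    starting complex + incoming ligand → leaving ligand + complex with one exchanged (k = 0.00410 M⁻¹ s⁻¹)
    complex with one exchanged + incoming ligand → leaving ligand + complex with two exchanged (k = 0.00360 M⁻¹ s⁻¹)
    crystals ⇌ complex with two exchanged, rate k3*(cs3 - [complex with two exchanged]) while solid is left; crystals form when [complex with two exchanged] > cs3 (solubility = 0.0770 M, k = 0.00280 s⁻¹)
    complex with two exchanged ⇌ isomer of the product (K = 0.180, k = 1.20 × 10⁻⁴ s⁻¹)

West ends at 91.8% of complex with two exchanged, crystals counted, with 0.703% of its incoming ligand left against the 0.837% from the count. The neighbouring flask is west with 0.080 M of starting complex. Its c(incoming ligand) is that of west and its count is 119, but two exchanges per complex reckon to leave 60.0% of the ligand, and it leaves 60%. Starting complex, the limiting reagent there, stands at 0%. That neighbouring flask ends at 84.7% of complex with two exchanged, with 15.3% as isomer of the product and 0% as crystals.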